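# Minutes of the meeting on the north flask

| flask | D | L | remark | time |
|---|---|---|---|---|
| north | 0.15 M | 0.15 mM | the very flask that is asked about, followed so far |  |
| south-west | 0.15 M | 0.30 mM | run made earlier |  |
| flask | 0.15 M | 0.150 mM |  | 30 min |

| run | time / min | D / % | E / % |
|---|---|---|---|
| north | 1.50 | 90.3 | 10.8 |
| north | 3.00 | 79.1 | 21.4 |
| north | 5.00 | 65.6 | 34.0 |
| north | 6.00 | 59.3 | 40.5 |
| north | 8.00 | 51.0 | 49.8 |
| north | 10.0 | 45.2 | 56.5 |
| south-west | 2.50 | 73.1 | 26.6 |
| south-west | 4.00 | 58.6 | 40.3 |
| south-west | 6.00 | 45.4 | 54.4 |
| south-west | 10.0 | 28.2 | 72.4 |
| south-west | 20.0 | 8.7 | 90.8 |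
| south-west | 30.0 | 3.5 | 95.9 |

(readings scatter by 0.5 percentage points)

1. part of the D that has reacted at 30 min
2. pH of the solution at 30 min

- L is the free proton; pH is minus the decimal logarithm of its molar concentration

Late times came first. The first speaker held that what counts at 30 min is how many times D has fallen by a factor e, and that the north flask has 0.794 such turnovers behind it at 10.0 min. She added that at a given cL, D falls in a pseudo-first-order way, and that the first reading of the south-west run shows a pace about twice that of the north run, on twice the L charged.

The second speaker supplied the pace for the remaining minutes. The last 4.00 min of the north run read 0.0679 min⁻¹. The last stretch of the south-west run, scaled to the north charge of L, read 0.0455 min⁻¹, and he took this as the pace with cL back near its charge. The meeting took the mean, 0.0567 min⁻¹.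

So the north flask's count at 30 min came to 1.93: this is the turnover count, the natural logarithm of D charged over D left. That makes 85.5 % reacted. He read the mean pace as cL averaging 1.25 of its charge over the minutes after 10.0 min, and the last pace as cL near its charge, and the meeting put the pH at 30 min close to that of the charged L, or a little below it.

The forecast, which differs from this reckoning, gave 81 % and pH 4, reading that “free proton seems to rise by about 0.06 mM”.

The flask gives 88.0 % and pH 3.76.

    D + L → X + L + E (k = 5.41 M⁻¹ s⁻¹)
    X ⇌ Z + L, settled at all times (K = 3.20 × 10⁻⁶ M)
    D → X + E (k = 4.24 × 10⁻⁶ s⁻¹)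
    X → G (k = 0.0148 s⁻¹)

The flask's turnover count at 30 min is 2.12, against the 1.93 reckoned. In this flask at 30.0 min the half-life of D by the step with L is 12 min, shorter than the 45 h by the step without L. In this flask at 6.80 min the step with L uses D 330 times as fast as the step without L. The neighbour flask, charged with 6.0 × 10⁻⁵ M of L, which is 0.400 of this flask's charge, reaches a count of 1.43, which is 0.675 of this flask's count. Its L stands at 175 % of its own charge, against 115 % in this flask.

The readings were computed from invented constants; the scatter is artificial.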